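The pitfall was to read the 1.20 M of protonated nucleophile as nucleophile on hand: it has to lose its proton before it can couple.

    electrophile + target → side product (k1 = 5.40 × 10⁻⁶ L mol⁻¹ s⁻¹)
    electrophile + nucleophile → acid set free + target (k2 = 1.40 × 10⁻⁵ L mol⁻¹ s⁻¹)
    acid set free + free base ⇌ salt of the base (K3 = 35300 L mol⁻¹, k3 = 0.00157 L mol⁻¹ s⁻¹)
    nucleophile + protic impurity → quenched reagent (k4 = 2.34 × 10⁻⁴ L mol⁻¹ s⁻¹)
    target ⇌ isomer of the product (K5 = 1.0, k5 = 3.96 × 10⁻⁵ s⁻¹)
    nucleophile + acid set free ⇌ protonated nucleophile, settled at all times (K6 = 1000 L mol⁻¹)

- north-west: electrophile 1.0 M; free base 1.20 M; protonated nucleophile 1.20 M; protic impurity 0.100 M; time 8.0 h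
- north-east: electrophile 1.0 M; free base 1.80 M; protonated nucleophile 1.20 M; protic impurity 0.100 M; time 8.0 h

* part of the electrophile that has reacted at the end, north-west
* part of the electrophile that has reacted at the end, north-east
* what raising the concentration of free base from its lowest to its highest value here does to the part of the electrophile that has reacted (changes below 5 percentage points count as none) (it falls / it rises / no change)

- percent here means electrophile units held: one side product counts as two
- run time (north-west): 8.0 h

I began with the release. Acid set free stands at balance with nucleophile, so free base, in taking acid, frees nucleophile at a rate equal to a release constant, k3/K6 = 1.57 × 10⁻⁶ s⁻¹, times protonated nucleophile times free base, divided by nucleophile. At given protonated nucleophile and free base, the more nucleophile stands, the slower it comes.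

My first way ignored every loss. The square of the nucleophile then grew in step with time, reaching 0.361 M north-west at the end. Its time average of 0.241 M gave 9.70% coupling in that north-west flask.

My second way counted the losses. Nucleophile goes to protic impurity, and each coupling uses one nucleophile while its acid takes up a second, so the pseudo-first-order loss constant, taken on the charged amounts, was 5.14 × 10⁻⁵ s⁻¹. Release equals loss north-west at 0.210 M, the standing nucleophile level: the square root of release constant times protonated nucleophile times free base, over the loss constant. The loss-free rise reaches this level after 2.70 h. Rising to it and then staying there gave 7.50% coupling north-west.

The two ways parted, and the first one cheated: because 2.70 h is shorter than the run, its end value stood higher than the level. I committed to the second. With protonated nucleophile and the loss constant held, the level goes as the square root of free base, so north-east came to 9.19% coupling, a gap of 1.7 percentage points, smaller than the margin.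

The forecast, starting from the view that “protonated nucleophile is the only source of free nucleophile”, gave 6.3% (5.3% to 7.5%) north-west, lower than mine, and 7.5% (6.3% to 9%) north-east, with the verdict no change.

The simulation gave 6.03% north-west and 7.39% north-east, a change of 1.4 points and so no change, both inside the forecast's ranges and both lower than my figures for coupling. With the north-west amounts at 8.00 h, the same balance of release against loss gave 0.186 M, and 0.177 M of nucleophile stood in that flask. In a neighbour flask like north-west but with 0.40 M of protic impurity, the balance on its amounts at 8.00 h gave 0.120 M, against 0.120 M of nucleophile standing there, and 4.58% of its electrophile had reacted.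

The rate constants stand for no real mixture.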